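A catalyst charge of 0.66 mol% is small, and cedar, ash, grey and ochre all carry it, so one working number per temperature should compare them.

in all of them: substrate 0.11 M; added ligand 1.1 mM

|  | coupling partner | capture agent | free catalyst | temperature | remark | time |
|---|---|---|---|---|---|---|
| cedar | 2.8 equiv (fed, over 10 h) | 2.2 mM | 0.66 mol% | 0 °C | run made earlier; the fed solution adds 0.50 times the starting volume |  |
| ash | 4.4 equiv (fed, over 10 h) | 2.2 mM | 0.66 mol% | 15 °C | run made earlier; the fed solution adds 0.50 times the starting volume |  |
| birch | 2 equiv (fed, over 10 h) | 2.2 mM | 0.33 mol% | 0 °C | run made earlier; the fed solution adds 0.50 times the starting volume |  |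
| grey | 2.00 equiv | 2.20 mM | 0.66 mol% | 5 °C | everything together at the start, the whole solution of coupling partner included, so that from the start the volume is larger by 0.50 times the starting volume | 10 h |
| ochre | 2.00 equiv (fed, over 10 h) | 2.20 mM | 0.66 mol% | 25 °C | the fed solution adds 0.50 times the starting volume | 10 h |

| run | time / h | target / % |
|---|---|---|
| cedar | 3.00 | 6.3 |
| cedar | 5.00 | 11.9 |
| cedar | 6.00 | 14.6 |
| cedar | 15.0 | 37.9 |
| cedar | 20.0 | 47.7 |
| cedar | 30.0 | 62.3 |
| ash | 1.33 | 8.1 |
| ash | 2.00 | 16.4 |
| ash | 3.00 | 28.7 |
| ash | 6.00 | 65.4 |
| ash | 10.0 | 94.6 |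
| ash | 15.0 | 97.6 |
| birch | 6.00 | 6.3 |
| birch | 15.0 | 17.6 |
| birch | 20.0 | 22.7 |
| birch | 30.0 | 29.9 |

(standard deviation of a reading: 0.3 percentage points)

- every charge counts on the volume at the start, and the solution that is fed holds the whole dose
- the analysis behind the earlier runs scatters by 0.3 percentage points, standard deviation

- which one finishes higher in amount of target, in percent of the substrate charged ("neither" within 2 percentage points) (grey / ochre / neither)
- amount of target at the end, in percent of the substrate charged, grey
- amount of target at the end, in percent of the substrate charged, ochre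

From a short window during the feed I read a pseudo-first-order constant k for substrate. Then I divide out what differs between runs. One term is b, the equivalents of coupling partner standing in the flask, fed so far less target made. The other is v, the volume over the starting volume, which thins both [coupling partner] and [free catalyst]. That leaves the working number w = k·v·v/b.

cedar: k = 0.0309 h⁻¹, b = 1.16, v = 1.23, w = 0.0402 h⁻¹

ash: k = 0.159 h⁻¹, b = 0.875, v = 1.12, w = 0.230 h⁻¹

My rule of thumb works in powers of ten: the thermal slope, the decades of w gained per kelvin, is read from these two runs.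

slope = 0.0506 K⁻¹

Grey starts with b = 2.00 and v = 1.50, and I hold the partner at its charge.

w = 0.0719 h⁻¹, k = 0.0639 h⁻¹, target = 47.2 %

The border of the rule is the feed, since ochre receives partner at f = 0.200 h⁻¹, in substrate's charge per hour. At the end of the feed, with one equivalent standing, the rule gives ochre these values.

w = 0.738 h⁻¹, k = 0.328 h⁻¹, k/f = 1.64

So ochre's constant stands higher than the feed rate, and past that ratio of one I hold the rule's number for ochre as a rough estimate. The dose in ochre matches the substrate after 5.00 h, and that constant over the remaining hours gives 80.6 %, which I take as my rough figure. I therefore expect ochre to finish higher.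

The forecast says ochre, with grey at 36 % and ochre at 92 %, ochre being “largely feed-limited”.

Grey ends at 49.1 % and ochre at 92.5 %, so ochre holds more target than grey. The flasks ran by this scheme:

    coupling partner + free catalyst ⇌ catalyst intermediate A (K = 2.10 M⁻¹, k = 2000 M⁻¹ h⁻¹, Ea = 38.0 kJ mol⁻¹, ΔH = 17.0 kJ mol⁻¹)
    substrate + catalyst intermediate A → catalyst intermediate B (k = 30000 M⁻¹ h⁻¹, Ea = 49.0 kJ mol⁻¹)
    catalyst intermediate B → free catalyst + target (k = 180 h⁻¹, Ea = 87.0 kJ mol⁻¹)
    free catalyst + added ligand ⇌ idle complex, settled at all times (K = 1100 M⁻¹, ΔH = 28.0 kJ mol⁻¹)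
    catalyst intermediate B + capture agent → trapped intermediate (k = 150 M⁻¹ h⁻¹, Ea = 42.0 kJ mol⁻¹)
    substrate + target → side product (k = 0.200 M⁻¹ h⁻¹, Ea = 82.0 kJ mol⁻¹)
    (constants at 25 °C)

At 10.0 h ochre still holds 52.5 % of its own charge of coupling partner. The slope carries 1.01 decades across the 20.0 K between the two flasks. From 5.00 h to 10.0 h substrate falls with a mean constant, taken from the two end points, of 0.0701 h⁻¹ in grey and 0.577 h⁻¹ in ochre, and these two means lie 0.915 decades apart.

(Readings and results are calculated for substances that don't exist; the scatter is artificial.)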